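# Proposed synthesis of 3-chlorodivaricatic acid (16)

## Analysis of the target

3-Chlorodivaricatic acid (16) is a depside: ring A, a 3-chloro-2-hydroxy-4-methoxy-6-propylbenzoyl unit, is joined through its C1 carbonyl to the 4'-oxygen of ring B, a 2'-hydroxy-6'-propylbenzoic acid, and this aryl ester is the only link between the two rings. There is no stereocenter and no fused or bridged ring, so the problem is one of regiochemistry and chemoselectivity on two highly substituted arenes. Ring A is fully differentiated, with a free hydroxyl on C2, chlorine on C3, a methoxy group on C4, propyl on C6 and hydrogen only on C5. Three groups are sensitive: the aryl ester, which strong nucleophiles or bases cleave or transesterify; the salicylic-type acid of ring B, which decarboxylates on heating or in acid and must stay masked until the end; and the aryl chloride, which reductive conditions can remove. The hard bond is the ester itself, because its carbonyl sits on C1 between the C2 oxygen and the C6 propyl, so that a classical approach must activate a 2,6-disubstituted, electron-rich benzoic acid and deliver it to one of the two phenols of ring B. The route rests on one observation: with the carbonyl carbon removed and the C2 hydroxyl written as its methyl ether, ring A becomes 2-chloro-1,3-dimethoxy-5-propylbenzene (6), which has a mirror plane through the C–Cl and C–propyl bonds and therefore two equivalent C–H positions. Either of them can become C1, and both rings then descend from the same 5-propylresorcinol (1).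

## Retrosynthetic reasoning

**16 to 15.** The last bond cut is the O–CH2 bond of a benzyl ester on ring B, which leads to 15. The acid stays masked to the end because a free β-resorcylic acid decarboxylates easily and would interfere as an acidic, chelating group in the earlier steps. A benzyl ester is chosen because hydrogenolysis is neutral and leaves the aryl ester alone. The forward step must break the benzylic C–O bond faster than the C–Cl bond.

**15 to 13.** The C2 hydroxyl of ring A is traced back to a methyl ether, 13. With both ring A oxygens methylated the arene precursor is symmetric, and no free phenol sits next to the reacting carbon to be acylated itself. The cut is made at C2 and not at C4 because only the C2 methoxy lies next to the ester carbonyl. The forward reaction is a chelation-controlled dealkylation by a boron Lewis acid, which must leave the C4 methoxy and the aryl ester in place.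

**13 to 7 + 12 + 11.** The central disconnection removes the ester carbonyl as carbon monoxide 12. It cuts both the C1–C(=O) bond and the C(=O)–O bond and leaves aryl iodide 7 and phenol 11. Cutting only the C–O bond would leave a 2,6-disubstituted benzoic acid to activate, which is the recognised weak point of depside synthesis. Cutting both bonds lets the carbonyl be assembled on a metal, where the crowding matters far less, and makes the ring A partner a simple halide of a symmetric arene. The gain is full convergence and two skeletal bonds in one operation. The forward reaction must insert into C–I while ignoring C–Cl, and must acylate the 4-OH of 11 while leaving its hydrogen-bonded 2-OH.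

**7 to 6.** The C–I bond is cut to give 6. The two C–H positions of 6 are equivalent, and each is activated by one ortho and one para methoxy group. Electrophilic iodination therefore needs no directing device; it only has to stop after one substitution.

**6 to 4 (through 5).** The C–Cl bond is cut next, leading to 4 through its 2-lithio derivative 5. Electrophilic chlorination would go to the positions para to methoxy. Deprotonation instead selects the hydrogen between the two ethers, the most acidic in the ring, and a chlorine donor traps the anion. Placing chlorine before iodine also means that no exchangeable halogen is present when the alkyllithium is used.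

**4 to 1 + 2.** The two O–CH3 bonds are cut, giving 1 and dimethyl sulfate 2. The second methylation passes through monoether 3.

**11 to 9 + 10, and 9 to 1 (through 8).** On the ring B side, 11 is cut at the ester O–CH2 bond to acid 9 and benzyl bromide 10, and 9 at its C–CO2H bond to 1. The forward carboxylation is a chelation-driven ortho carboxylation in which magnesium salt 8 is the thermodynamic sink. Alkylation of the carboxyl group in the presence of two phenols relies on the large difference in acidity. Both halves of the depside thus start from 1.

## Alternatives that were turned down

Alternative 1: Ring A is folded from an acyclic chlorinated polyketide equivalent instead of being taken from an existing arene.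
- Disconnection: the C1–C6 bond of ring A, leading back to benzyl (6E)-4-chloro-7-methoxy-3,5-dioxodec-6-enoate (A2), a tetraketide whose terminal carbonyl is masked as a methyl enol ether.
- Forward key step: two equivalents of a lithium silylamide base would form the dianion of A2. The carbanion between the ester and the C3 ketone adds to the enol ether carbon, the methoxy group is expelled, and tautomerisation gives benzyl 3-chloro-2,4-dihydroxy-6-propylbenzoate (A1).
- For it: chlorine, both oxygens, propyl and the carboxyl carbon are all placed by the chain, so no arene substitution needs regiocontrol. The C2 hydroxyl of A1 emerges free, which spares the demethylation of step 7. On that point this alternative is the stronger one.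
- Against it: A2 is a 2-chloro-1,3-diketone flanked by further acidic sites. Such compounds are prone to retro-Claisen cleavage, loss of chlorine and closure through oxygen to pyranones, and A2 needs several steps of its own. A1 still has two free phenols, so C4 must be methylated selectively, the benzyl ester removed, and the resulting 2,6-disubstituted acid joined to 11.
- Comparison: the key step leaves the hindered aryl ester, the hardest bond of the target, untouched. The chosen strategy takes ring A intact from 1 in three steps and spends its key step on exactly that bond.

Alternative 2: The C6–propyl and C1–carboxyl bonds of ring A are cut together.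
- Disconnection: back to an aryne derived from the symmetric 5-bromo-2-chloro-1,3-dimethoxybenzene (A4).
- Forward key step: a hindered lithium amide would remove from A4 the hydrogen between bromine and methoxy, with loss of the bromine. A propyl Grignard reagent adds to the aryne carbon remote from the methoxy group, which places the new carbanion next to the inductively stabilising oxygen. Carboxylation gives 3-chloro-2,4-dimethoxy-6-propylbenzoic acid (A3).
- For it: two adjacent substituents are set in one pot with regiochemistry dictated by the ether, and A4 is as symmetric as 6. The path to A3 is at least as short as steps 1 to 3, so on step count for ring A this alternative equals or beats the chosen route.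
- Against it: the amide base and the Grignard reagent compete for the aryne, and halogen–metal exchange at C–Br competes with deprotonation. More important, A3 is exactly the 2,6-disubstituted benzoic acid whose esterification with a phenol is the known bottleneck. It would need activation as an acid chloride or mixed anhydride, followed by the same two end-game steps.
- Comparison: the chosen strategy gives up nothing in length and removes that activation by letting the carbonyl arrive as 12 on palladium. The same acid as A3 is kept in reserve as F2 in the fallback for step 6.

Alternative 3: Ring A is built by cycloaddition directly on the ring B ester.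
- Disconnection: the C1–C2 and C5–C6 bonds, giving benzyl 4-(hex-2-ynoyloxy)-2-hydroxy-6-propylbenzoate (A7) as dienophile and (1E)-2-chloro-1,3-dimethoxy-1-(trimethylsilyloxy)buta-1,3-diene (A6) as diene.
- Forward key step: the nucleophilic methylene terminus of A6 bonds to the propyl-bearing alkyne carbon of A7 and the acetal carbon bonds to the carbon next to the ester. Loss of the acetal methoxy group aromatises the adduct, and desilylation leaves the C2 phenol. The product is benzyl 4-[(3-chloro-2-hydroxy-4-methoxy-6-propylbenzoyl)oxy]-2-hydroxy-6-propylbenzoate (A5), which is the same compound as 15.
- For it: this is the most convergent plan on paper. The ester is made from an unhindered alkynoic acid before ring A exists, and in A5 ring A arrives with C2–OH free and C4–OMe in place. Only one step separates A5 from the target, against two after the key step of the chosen route, so on end-game economy and on avoiding the demethylation it is the stronger plan.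
- Against it: a 3-alkylpropiolate is a poor dienophile, and the chlorine lowers the donor ability of the diene and adds bulk between both reacting termini. Forcing conditions would be needed with a diene that is hydrolytically and thermally fragile. The aryl ester of A7 is an activated acyl donor that the ketene acetal can attack at the carbonyl, or the reaction can stop after conjugate addition. The free 2-OH of A7 is a proton source that quenches silyl ketene acetals, so ring B would need an extra protecting group. Preparing A6 pure is a project in itself.
- Comparison: the chosen strategy is one step longer after the key step than the path through A5. In return it uses a catalytic reaction class with broad precedent, stable and simple reagents, and a ring A fragment whose substitution pattern is secured by symmetry and not by the regiochemistry of a cycloaddition.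

Key step: step 6

Assumption: carboxylation of 1 with MeOMgOCO2Me is taken to follow the course known for other 5-alkylresorcinols, that is, attack at the carbon between a hydroxyl and the alkyl group; a fallback covers the other outcome.

## Route

Step 1
Reactants: 1 5-propylresorcinol; 2 dimethyl sulfate
Product: 4 1,3-dimethoxy-5-propylbenzene, via monomethyl ether 3 (not isolated)
Conditions: Me2SO4, K2CO3, acetone, reflux
Reagents that add atoms: dimethyl sulfate 2, COS(=O)(=O)OC
Why: Williamson O-methylation of both phenols; monoether 3 is alkylated as readily as 1, so excess 2 should carry it through to 4, and C-alkylation is negligible with K2CO3 in acetone.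

Step 2
Reactants: 4 1,3-dimethoxy-5-propylbenzene
Product: 6 2-chloro-1,3-dimethoxy-5-propylbenzene, via aryllithium 5 (not isolated)
Conditions: n-BuLi, THF, 0 °C to rt; then C2Cl6, −78 °C to rt
Reagents that add atoms: hexachloroethane, ClC(Cl)(Cl)C(Cl)(Cl)Cl
Why: Directed ortho-metalation: the hydrogen between the two methoxy groups is the most acidic in 4 and both oxygens coordinate lithium, so n-BuLi should give 5 only; C2Cl6 then transfers chlorine to the aryllithium with loss of C2Cl4 and LiCl. Electrophilic chlorination would instead go para to methoxy, which is why metalation is used.

Step 3
Reactants: 6 2-chloro-1,3-dimethoxy-5-propylbenzene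
Product: 7 2-chloro-4-iodo-1,3-dimethoxy-5-propylbenzene
Conditions: NIS, CF3CO2H (cat.), MeCN, rt, dark
Reagents that add atoms: N-iodosuccinimide, O=C1CCC(=O)N1I
Why: Electrophilic aromatic iodination; the two open positions of 6 are equivalent and each is ortho to one methoxy and para to the other, so only one monoiodide can form. One equivalent of reagent, together with the crowding and mild deactivation caused by the first iodine, should hold the reaction at monosubstitution.

Step 4
Reactants: 1 5-propylresorcinol
Product: 9 2,4-dihydroxy-6-propylbenzoic acid, via magnesium chelate 8 (not isolated)
Conditions: MeOMgOCO2Me (2 M in DMF), 120 °C; then cold aq HCl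
Reagents that add atoms: methoxymagnesium methyl carbonate, CO[Mg]OC(=O)OC
Why: Chelation-driven ortho-carboxylation of a phenol (a Kolbe–Schmitt-type reaction under magnesium control): CO2 is delivered next to a magnesium phenoxide and the product is held as chelate 8, which pulls the reversible carboxylation forward. Cold acidification should release 9 without decarboxylation.

Step 5
Reactants: 9 2,4-dihydroxy-6-propylbenzoic acid; 10 benzyl bromide
Product: 11 benzyl 2,4-dihydroxy-6-propylbenzoate
Conditions: BnBr, KHCO3, DMF, rt
Reagents that add atoms: benzyl bromide 10, BrCc1ccccc1
Why: SN2 O-alkylation of a carboxyl group; KHCO3 deprotonates the carboxylic acid but not the phenols, so benzylation should be confined to the acid, and room temperature avoids decarboxylation of 9.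

Step 6
Reactants: 7 2-chloro-4-iodo-1,3-dimethoxy-5-propylbenzene; 11 benzyl 2,4-dihydroxy-6-propylbenzoate; 12 carbon monoxide
Product: 13 benzyl 4-[(3-chloro-2,4-dimethoxy-6-propylbenzoyl)oxy]-2-hydroxy-6-propylbenzoate
Conditions: Pd(OAc)2 (5 mol %), Xantphos (7.5 mol %), CO (1 atm), Et3N, toluene, 90 °C
Reagents that add atoms: carbon monoxide 12, [C-]#[O+]
Why: Pd(OAc)2 is reduced in the flask to zerovalent palladium, which as its Xantphos complex inserts into the C–I bond of 7; carbon monoxide 12 then coordinates and the aryl group migrates onto it to give an aroyl complex of divalent palladium, a step that relieves crowding because it moves the metal one atom away from the doubly ortho-substituted ring carbon. The 4-phenoxide of 11, formed with Et3N, then displaces the metal from the aroyl group, either by attack at the acyl carbon or through an aroyl(aryloxy)palladium species that eliminates reductively, releasing 13 and zerovalent palladium while Et3N takes up HI. The reaction type is the known palladium-catalysed aryloxycarbonylation of aryl iodides with phenols, for which the wide-bite-angle ligand Xantphos is established at atmospheric CO pressure. No ring closes and no stereocenter forms. Two chemoselectivities are needed: insertion must take C–I and leave C–Cl, which the much weaker C–I bond secures, helped by the chloride lying between two methoxy groups on an electron-rich ring; and acylation must take the 4-OH of 11, which is free and the more acidic hydroxyl (para to the ester), whereas the 2-OH is tied up in a hydrogen bond to the ester carbonyl. The benzyl ester is inert to zerovalent palladium under these conditions, and the product ester is shielded from transesterification by the same 2,6-disubstitution that makes it hard to build classically.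

Step 7
Reactants: 13 benzyl 4-[(3-chloro-2,4-dimethoxy-6-propylbenzoyl)oxy]-2-hydroxy-6-propylbenzoate
Product: 15 benzyl 4-[(3-chloro-2-hydroxy-4-methoxy-6-propylbenzoyl)oxy]-2-hydroxy-6-propylbenzoate, via bis(dichloroboron) chelate 14 (not isolated)
Conditions: BCl3 (2.5 equiv), CH2Cl2, −78 to 0 °C; then H2O
Reagents that add atoms: none
Why: Chelation-controlled Lewis acid dealkylation: BCl3 binds the ring A ester carbonyl and the adjacent C2 methoxy oxygen in a six-membered chelate and chloride removes the methyl group as CH3Cl, while a further equivalent is taken up by the ring B salicylate hydroxyl with loss of HCl, which is why an excess is used. Both aryloxyboron dichloride units of 14 are hydrolysed on work-up. The C4 methoxy cannot chelate and should survive at or below 0 °C, and the aryl ester offers chloride no easy path to cleavage.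

Step 8
Reactants: 15 benzyl 4-[(3-chloro-2-hydroxy-4-methoxy-6-propylbenzoyl)oxy]-2-hydroxy-6-propylbenzoate
Product: 16 3-chlorodivaricatic acid
Conditions: H2 (1 atm), 10% Pd/C, EtOAc, rt
Reagents that add atoms: none
Why: Catalytic hydrogenolysis of the benzylic C–O bond of a benzyl ester, which on Pd on carbon in a neutral, base-free solvent is much faster than hydrogenolysis of an aryl C–Cl bond; the reaction is to be stopped once one equivalent of H2 is taken up. The aryl ester and both arenes are inert under these conditions.

## Compound list

1 | 5-propylresorcinol (5-propylbenzene-1,3-diol) | CCCc1cc(O)cc(O)c1 | starting material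
2 | dimethyl sulfate | COS(=O)(=O)OC | starting material
3 | 3-methoxy-5-propylphenol (formed in the flask, step 1) | CCCc1cc(O)cc(OC)c1 | intermediate
4 | 1,3-dimethoxy-5-propylbenzene | CCCc1cc(OC)cc(OC)c1 | intermediate
5 | (2,6-dimethoxy-4-propylphenyl)lithium (formed in the flask, step 2) | CCCc1cc(OC)c([Li])c(OC)c1 | intermediate
6 | 2-chloro-1,3-dimethoxy-5-propylbenzene | CCCc1cc(OC)c(Cl)c(OC)c1 | intermediate
7 | 2-chloro-4-iodo-1,3-dimethoxy-5-propylbenzene | CCCc1cc(OC)c(Cl)c(OC)c1I | intermediate
8 | magnesium 2-carboxylato-5-hydroxy-3-propylphenolate (formed in the flask, step 4) | CCCc1cc(O)cc([O-])c1C(=O)[O-].[Mg+2] | intermediate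
9 | 2,4-dihydroxy-6-propylbenzoic acid | CCCc1cc(O)cc(O)c1C(=O)O | intermediate
10 | benzyl bromide | BrCc1ccccc1 | starting material
11 | benzyl 2,4-dihydroxy-6-propylbenzoate | CCCc1cc(O)cc(O)c1C(=O)OCc1ccccc1 | intermediate
12 | carbon monoxide | [C-]#[O+] | starting material
13 | benzyl 4-[(3-chloro-2,4-dimethoxy-6-propylbenzoyl)oxy]-2-hydroxy-6-propylbenzoate | CCCc1cc(OC(=O)c2c(CCC)cc(OC)c(Cl)c2OC)cc(O)c1C(=O)OCc1ccccc1 | intermediate
14 | benzyl 4-({3-chloro-2-[(dichloroboranyl)oxy]-4-methoxy-6-propylbenzoyl}oxy)-2-[(dichloroboranyl)oxy]-6-propylbenzoate (formed in the flask, step 7) | CCCc1cc(OC(=O)c2c(CCC)cc(OC)c(Cl)c2OB(Cl)Cl)cc(OB(Cl)Cl)c1C(=O)OCc1ccccc1 | intermediate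
15 | benzyl 4-[(3-chloro-2-hydroxy-4-methoxy-6-propylbenzoyl)oxy]-2-hydroxy-6-propylbenzoate | CCCc1cc(OC(=O)c2c(CCC)cc(OC)c(Cl)c2O)cc(O)c1C(=O)OCc1ccccc1 | intermediate
16 | 3-chlorodivaricatic acid, 4-[(3-chloro-2-hydroxy-4-methoxy-6-propylbenzoyl)oxy]-2-hydroxy-6-propylbenzoic acid | CCCc1cc(OC(=O)c2c(CCC)cc(OC)c(Cl)c2O)cc(O)c1C(=O)O | target

## Step count and risk

Total step count: 8. Longest linear sequence: 6 steps (steps 1, 2, 3, 6, 7, 8). The ring B branch (steps 4 and 5) joins at step 6.

**Step 6 (key step).** The most likely failure is stalled turnover. Oxidative addition at an electron-rich C–I bond with two ortho substituents is slow, and capture of the hindered aroyl–palladium intermediate by a weakly nucleophilic phenoxide is slow as well. Reductive loss of iodine or interception of the aroyl complex by traces of water can then take over. The fallback sets out from 7 and comes back at 13. Iodine–magnesium exchange on 7 with i-PrMgCl·LiCl in THF would give (3-chloro-2,4-dimethoxy-6-propylphenyl)magnesium chloride F1. Treatment with CO2 and then dilute HCl would give 3-chloro-2,4-dimethoxy-6-propylbenzoic acid F2. Trifluoroacetic anhydride in toluene would convert F2 into 3-chloro-2,4-dimethoxy-6-propylbenzoic trifluoroacetic anhydride F3. F3 ionises easily to an acylium ion because the ring is electron-rich and the carbonyl is already twisted out of conjugation, and it would acylate the free 4-OH of 11 to give 13.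

**Step 7.** The ether cleavage may be incomplete or unselective. The ring A ester carbonyl is twisted out of the ring plane and chelates boron less well than a coplanar carbonyl, so warming may be needed, and the C4 methoxy may then begin to cleave. The boron chelate on the ring B salicylate also activates the benzyl ester toward attack by chloride; loss of the benzyl ester is harmless, since it leads on to 16. The fallback sets out from 7 and comes back at 15, moving the demethylation to a stage where neither a benzyl ester nor the aryl ester is present. Compound 7 is converted as above into (3-chloro-2,4-dimethoxy-6-propylphenyl)magnesium chloride F1 and 3-chloro-2,4-dimethoxy-6-propylbenzoic acid F2. BCl3 in CH2Cl2 would bind the carboxyl group of F2 and cleave the neighbouring methoxy group, giving 2,8-dichloro-7-methoxy-5-propyl-4H-1,3,2-benzodioxaborinin-4-one F4. Aqueous work-up would hydrolyse F4 to 3-chloro-2-hydroxy-4-methoxy-6-propylbenzoic acid F5. Trifluoroacetic anhydride in toluene would turn F5 into 3-chloro-2-hydroxy-4-methoxy-6-propylbenzoic trifluoroacetic anhydride F6, which would acylate the 4-OH of 11 to give 15. This last operation is the classical condensation used to make depsides from 2-hydroxy acids.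

**Step 8.** Reductive loss of the ring A chlorine may compete with benzyl C–O hydrogenolysis, especially if the reaction runs past one equivalent of H2. The fallback sets out from 15 and comes back at 16 without any reducing agent. BCl3 in CH2Cl2 at −78 °C with pentamethylbenzene as benzyl cation scavenger should cleave the benzyl ester by Lewis acid-assisted ionisation and give 16 after aqueous work-up. No new compound is made on the way. Applied to 13 with more BCl3, the same treatment would merge steps 7 and 8.

**Step 4.** Carboxylation may occur between the two hydroxyls instead of next to the propyl group, and the β-resorcylic acid may decarboxylate during acidic work-up or on warming. The fallback sets out from 1 and comes back at 9, relying on electrophilic substitution para to a hydroxyl instead of chelation. Vilsmeier formylation of 1 (POCl3, DMF) would give N-[(2,4-dihydroxy-6-propylphenyl)methylidene]-N-methylmethanaminium chloride F7. Aqueous hydrolysis would give 2,4-dihydroxy-6-propylbenzaldehyde F8. Pinnick oxidation (NaClO2, NaH2PO4, sulfamic acid as hypochlorite scavenger, aqueous dioxane) would then give 9.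

## Further compounds

F1 | step 6 | (3-chloro-2,4-dimethoxy-6-propylphenyl)magnesium chloride | CCCc1cc(OC)c(Cl)c(OC)c1[Mg]Cl
F2 | step 6 | 3-chloro-2,4-dimethoxy-6-propylbenzoic acid | CCCc1cc(OC)c(Cl)c(OC)c1C(=O)O
F3 | step 6 | 3-chloro-2,4-dimethoxy-6-propylbenzoic trifluoroacetic anhydride | CCCc1cc(OC)c(Cl)c(OC)c1C(=O)OC(=O)C(F)(F)F
F4 | step 7 | 2,8-dichloro-7-methoxy-5-propyl-4H-1,3,2-benzodioxaborinin-4-one | CCCc1cc(OC)c(Cl)c2OB(Cl)OC(=O)c12
F5 | step 7 | 3-chloro-2-hydroxy-4-methoxy-6-propylbenzoic acid | CCCc1cc(OC)c(Cl)c(O)c1C(=O)O
F6 | step 7 | 3-chloro-2-hydroxy-4-methoxy-6-propylbenzoic trifluoroacetic anhydride | CCCc1cc(OC)c(Cl)c(O)c1C(=O)OC(=O)C(F)(F)F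
F0 | step 8 | none | none
F7 | step 4 | N-[(2,4-dihydroxy-6-propylphenyl)methylidene]-N-methylmethanaminium chloride | CCCc1cc(O)cc(O)c1C=[N+](C)C.[Cl-]
F8 | step 4 | 2,4-dihydroxy-6-propylbenzaldehyde | CCCc1cc(O)cc(O)c1C=O
A1 | alternative 1 | benzyl 3-chloro-2,4-dihydroxy-6-propylbenzoate | CCCc1cc(O)c(Cl)c(O)c1C(=O)OCc1ccccc1
A2 | alternative 1 | benzyl (6E)-4-chloro-7-methoxy-3,5-dioxodec-6-enoate | CO/C(CCC)=C/C(=O)C(Cl)C(=O)CC(=O)OCc1ccccc1
A3 | alternative 2 | 3-chloro-2,4-dimethoxy-6-propylbenzoic acid | CCCc1cc(OC)c(Cl)c(OC)c1C(=O)O
A4 | alternative 2 | 5-bromo-2-chloro-1,3-dimethoxybenzene | COc1cc(Br)cc(OC)c1Cl
A5 | alternative 3 | benzyl 4-[(3-chloro-2-hydroxy-4-methoxy-6-propylbenzoyl)oxy]-2-hydroxy-6-propylbenzoate | CCCc1cc(OC(=O)c2c(CCC)cc(OC)c(Cl)c2O)cc(O)c1C(=O)OCc1ccccc1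
A6 | alternative 3 | (1E)-2-chloro-1,3-dimethoxy-1-(trimethylsilyloxy)buta-1,3-diene | C=C(OC)/C(Cl)=C(/OC)O[Si](C)(C)C
A7 | alternative 3 | benzyl 4-(hex-2-ynoyloxy)-2-hydroxy-6-propylbenzoate | CCCC#CC(=O)Oc1cc(O)c(C(=O)OCc2ccccc2)c(CCC)c1
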